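## Retrosynthetic overview

1. Target ⇒ its heptabenzyl ether; all seven benzyl groups leave in one final hydrogenolysis.
2. Flavanone ring C (O1–C2 bond, the only ring made in the route and the only stereocentre) ⇒ enantioselective 6-endo oxa-Michael closure of a 2'-hydroxychalcone.
3. Chalcone ⇒ Claisen–Schmidt condensation of 2-hydroxy-4,6-bis(benzyloxy)acetophenone with a biaryl aldehyde.
4. Biaryl aldehyde ⇒ Suzuki coupling of 6-iodo-7,3',4'-tri-O-benzylluteolin with the boronate of 3,4-bis(benzyloxy)-5-bromobenzaldehyde.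
5. Ring order: the flavone rings A, B and C are bought intact as luteolin; the flavanone ring C is closed in the C–O bond-forming key step, just before deprotection.

Assumption: luteolin (bulk, plant-derived) is taken as a cheap commercial starting material.
Assumption: the sense of induction of the new catalyst is not known in advance; the (S,S)-catalyst is written, and its (R,R)-antipode is used if a pilot run gives the 2R product.

## Route

Step 1
Reactants: 1 luteolin; 2 benzyl bromide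
Product: 3 7-(benzyloxy)-2-[3,4-bis(benzyloxy)phenyl]-5-hydroxy-4H-chromen-4-one
Conditions: BnBr (3.2 equiv), K2CO3 (3.5 equiv), DMF, rt, 16 h
Reagents that add atoms: benzyl bromide (2), BrCc1ccccc1
Why: Williamson etherification; the 5-OH is hydrogen-bonded to the C4 carbonyl and is the least reactive hydroxyl, so the 7-, 3'- and 4'-OH are benzylated and the 5-OH stays free.

Step 2
Reactants: 3 7-(benzyloxy)-2-[3,4-bis(benzyloxy)phenyl]-5-hydroxy-4H-chromen-4-one; 4 benzyltrimethylammonium dichloroiodate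
Product: 5 7-(benzyloxy)-2-[3,4-bis(benzyloxy)phenyl]-5-hydroxy-6-iodo-4H-chromen-4-one
Conditions: BnMe3N+ ICl2− (1.1 equiv), CaCO3, CH2Cl2/MeOH 5:2, rt, 12 h
Reagents that add atoms: benzyltrimethylammonium dichloroiodate (4), C[N+](C)(C)Cc1ccccc1.Cl[I-]Cl
Why: Electrophilic aromatic iodination; in 5-hydroxy-7-alkoxyflavones this reagent iodinates C6, ortho to the free chelated 5-OH, in preference to C8, and ring B, conjugated to the pyrone, is much less reactive.

Step 3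
Reactants: 6 5-bromo-3,4-dihydroxybenzaldehyde; 2 benzyl bromide
Product: 7 3,4-bis(benzyloxy)-5-bromobenzaldehyde
Conditions: BnBr (2.3 equiv), K2CO3 (3 equiv), DMF, 60 °C, 6 h
Reagents that add atoms: benzyl bromide (2), BrCc1ccccc1
Why: Williamson etherification of both catechol hydroxyls, which have no competing nucleophilic site.

Step 4
Reactants: 7 3,4-bis(benzyloxy)-5-bromobenzaldehyde; 8 bis(pinacolato)diboron; 5 7-(benzyloxy)-2-[3,4-bis(benzyloxy)phenyl]-5-hydroxy-6-iodo-4H-chromen-4-one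
Product: 10 3,4-bis(benzyloxy)-5-{7-(benzyloxy)-2-[3,4-bis(benzyloxy)phenyl]-5-hydroxy-4-oxo-4H-chromen-6-yl}benzaldehyde, via pinacol boronate 9 (not isolated)
Conditions: 7 (1.3 equiv), B2pin2 (1.35 equiv), PdCl2(dppf) (3 mol %), KOAc, 1,4-dioxane, 90 °C, 4 h; then 5 (1.0 equiv), Pd(OAc)2 (5 mol %), SPhos (10 mol %), 3 M aq K3PO4, 90 °C, 12 h
Reagents that add atoms: bis(pinacolato)diboron (8), CC1(C)OB(OC1(C)C)B1OC(C)(C)C(C)(C)O1 (gives the boronate group of 9; no boron remains in 10)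
Why: One-pot Miyaura borylation and Suzuki–Miyaura coupling; the hindered partner is the iodide, SPhos is suited to tri-ortho-substituted biaryls, and the aldehyde and the free 5-OH tolerate both stages.

Step 5
Reactants: 11 2,4,6-trihydroxyacetophenone; 2 benzyl bromide
Product: 12 1-[2,4-bis(benzyloxy)-6-hydroxyphenyl]ethan-1-one
Conditions: BnBr (2.05 equiv), K2CO3 (2.2 equiv), DMF, 0 °C to rt, 12 h
Reagents that add atoms: benzyl bromide (2), BrCc1ccccc1
Why: Williamson etherification; one ortho hydroxyl stays locked in a hydrogen bond to the acetyl group and is not alkylated with two equivalents of bromide.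

Step 6
Reactants: 12 1-[2,4-bis(benzyloxy)-6-hydroxyphenyl]ethan-1-one; 10 3,4-bis(benzyloxy)-5-{7-(benzyloxy)-2-[3,4-bis(benzyloxy)phenyl]-5-hydroxy-4-oxo-4H-chromen-6-yl}benzaldehyde
Product: 13 (E)-1-[2,4-bis(benzyloxy)-6-hydroxyphenyl]-3-(3,4-bis(benzyloxy)-5-{7-(benzyloxy)-2-[3,4-bis(benzyloxy)phenyl]-5-hydroxy-4-oxo-4H-chromen-6-yl}phenyl)prop-2-en-1-one
Conditions: KOH (50% aq, 10 equiv), EtOH/THF 1:1, rt, 36 h; then AcOH, 0 °C
Reagents that add atoms: none
Why: Claisen–Schmidt condensation (crossed aldol, E1cB dehydration) gives the E-enone; in strong base the chalcone rests as its 2'-phenoxide, which does not cyclise, and the flavone is protected from hydroxide as its 5-phenoxide at room temperature.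

Step 7
Reactants: 13 (E)-1-[2,4-bis(benzyloxy)-6-hydroxyphenyl]-3-(3,4-bis(benzyloxy)-5-{7-(benzyloxy)-2-[3,4-bis(benzyloxy)phenyl]-5-hydroxy-4-oxo-4H-chromen-6-yl}phenyl)prop-2-en-1-one
Product: 14 (2S)-5,7-bis(benzyloxy)-2-(3,4-bis(benzyloxy)-5-{7-(benzyloxy)-2-[3,4-bis(benzyloxy)phenyl]-5-hydroxy-4-oxo-4H-chromen-6-yl}phenyl)-2,3-dihydro-4H-chromen-4-one
Conditions: (S,S)-imidodiphosphorimidate acid C74H33F30N3O8P2S2 (two (S)-3,3'-bis[3,5-bis(trifluoromethyl)phenyl]-BINOL phosphorus units joined by NH, each P=N–SO2CF3; 5 mol %), 5 Å MS, CHCl3, −20 °C, 48 h; then Et3N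
Reagents that add atoms: none
Why: Proposed new method: a confined, strongly acidic chiral imidodiphosphorimidate catalyses the direct enantioselective 6-endo-trig oxa-Michael cyclisation of an unactivated 2'-hydroxychalcone; the acid protonates the chalcone carbonyl in the rotamer that places the phenol over C-β (the 6'-benzyloxy oxygen helps hold it), the resulting hydroxyallyl cation (stabilised by the para-benzyloxy group of ring B) is paired with the chiral anion, whose pocket leaves the Si face of C-β open and whose sulfonyl oxygen takes up the phenolic proton as the O1–C2 bond forms, and enol tautomerisation gives the (2S)-flavanone under kinetic control at low temperature; the closest known reaction types are the racemic Brønsted acid cyclisation of 2'-hydroxychalcones, the chiral phosphoric acid aza-Michael cyclisation of 2'-aminochalcones, imidodiphosphorimidate-catalysed intramolecular hydroalkoxylation of alkenes, and the thiourea-catalysed oxa-Michael closure of doubly activated alkylidene β-ketoesters.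

Step 8
Reactants: 14 (2S)-5,7-bis(benzyloxy)-2-(3,4-bis(benzyloxy)-5-{7-(benzyloxy)-2-[3,4-bis(benzyloxy)phenyl]-5-hydroxy-4-oxo-4H-chromen-6-yl}phenyl)-2,3-dihydro-4H-chromen-4-one
Product: 15 (2S)-2-{3-[2-(3,4-dihydroxyphenyl)-5,7-dihydroxy-4-oxo-4H-chromen-6-yl]-4,5-dihydroxyphenyl}-5,7-dihydroxy-2,3-dihydro-4H-chromen-4-one
Conditions: H2 (1 atm), 10% Pd/C, THF/MeOH 1:1, rt, 3 h; filter, neutral work-up, no base
Reagents that add atoms: none
Why: Catalytic hydrogenolysis cleaves all seven aryl benzyl ethers under neutral conditions, which leave the flavone C2=C3 bond, both carbonyls and the base-sensitive C2 stereocentre untouched when the reaction is stopped at full debenzylation.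

## Compound list

1 | luteolin, 2-(3,4-dihydroxyphenyl)-5,7-dihydroxy-4H-chromen-4-one | O=c1cc(-c2ccc(O)c(O)c2)oc2cc(O)cc(O)c12 | starting material
2 | benzyl bromide | BrCc1ccccc1 | starting material
3 | 7-(benzyloxy)-2-[3,4-bis(benzyloxy)phenyl]-5-hydroxy-4H-chromen-4-one | O=c1cc(-c2ccc(OCc3ccccc3)c(OCc3ccccc3)c2)oc2cc(OCc3ccccc3)cc(O)c12 | intermediate
4 | benzyltrimethylammonium dichloroiodate | C[N+](C)(C)Cc1ccccc1.Cl[I-]Cl | starting material
5 | 7-(benzyloxy)-2-[3,4-bis(benzyloxy)phenyl]-5-hydroxy-6-iodo-4H-chromen-4-one | O=c1cc(-c2ccc(OCc3ccccc3)c(OCc3ccccc3)c2)oc2cc(OCc3ccccc3)c(I)c(O)c12 | intermediate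
6 | 5-bromo-3,4-dihydroxybenzaldehyde | O=Cc1cc(O)c(O)c(Br)c1 | starting material
7 | 3,4-bis(benzyloxy)-5-bromobenzaldehyde | O=Cc1cc(Br)c(OCc2ccccc2)c(OCc2ccccc2)c1 | intermediate
8 | bis(pinacolato)diboron | CC1(C)OB(OC1(C)C)B1OC(C)(C)C(C)(C)O1 | starting material
9 | 3,4-bis(benzyloxy)-5-(4,4,5,5-tetramethyl-1,3,2-dioxaborolan-2-yl)benzaldehyde | O=Cc1cc(B2OC(C)(C)C(C)(C)O2)c(OCc2ccccc2)c(OCc2ccccc2)c1 | intermediate
10 | 3,4-bis(benzyloxy)-5-{7-(benzyloxy)-2-[3,4-bis(benzyloxy)phenyl]-5-hydroxy-4-oxo-4H-chromen-6-yl}benzaldehyde | O=Cc1cc(OCc2ccccc2)c(OCc2ccccc2)c(-c2c(OCc3ccccc3)cc3oc(-c4ccc(OCc5ccccc5)c(OCc5ccccc5)c4)cc(=O)c3c2O)c1 | intermediate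
11 | 2,4,6-trihydroxyacetophenone | CC(=O)c1c(O)cc(O)cc1O | starting material
12 | 1-[2,4-bis(benzyloxy)-6-hydroxyphenyl]ethan-1-one | CC(=O)c1c(O)cc(OCc2ccccc2)cc1OCc1ccccc1 | intermediate
13 | (E)-1-[2,4-bis(benzyloxy)-6-hydroxyphenyl]-3-(3,4-bis(benzyloxy)-5-{7-(benzyloxy)-2-[3,4-bis(benzyloxy)phenyl]-5-hydroxy-4-oxo-4H-chromen-6-yl}phenyl)prop-2-en-1-one | O=C(/C=C/c1cc(OCc2ccccc2)c(OCc2ccccc2)c(-c2c(OCc3ccccc3)cc3oc(-c4ccc(OCc5ccccc5)c(OCc5ccccc5)c4)cc(=O)c3c2O)c1)c1c(O)cc(OCc2ccccc2)cc1OCc1ccccc1 | intermediate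
14 | (2S)-5,7-bis(benzyloxy)-2-(3,4-bis(benzyloxy)-5-{7-(benzyloxy)-2-[3,4-bis(benzyloxy)phenyl]-5-hydroxy-4-oxo-4H-chromen-6-yl}phenyl)-2,3-dihydro-4H-chromen-4-one | O=C1C[C@@H](c2cc(OCc3ccccc3)c(OCc3ccccc3)c(-c3c(OCc4ccccc4)cc4oc(-c5ccc(OCc6ccccc6)c(OCc6ccccc6)c5)cc(=O)c4c3O)c2)Oc2cc(OCc3ccccc3)cc(OCc3ccccc3)c21 | intermediate
15 | (2S)-2-{3-[2-(3,4-dihydroxyphenyl)-5,7-dihydroxy-4-oxo-4H-chromen-6-yl]-4,5-dihydroxyphenyl}-5,7-dihydroxy-2,3-dihydro-4H-chromen-4-one | O=C1C[C@@H](c2cc(O)c(O)c(-c3c(O)cc4oc(-c5ccc(O)c(O)c5)cc(=O)c4c3O)c2)Oc2cc(O)cc(O)c21 | target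

## Step count and risk

Total steps: 8 (7 if the catalogue compound 12 is bought).
Longest linear sequence: 6 (steps 1, 2, 4, 6, 7, 8 from luteolin).

Three steps most likely to fail:

**Step 4 (one-pot borylation and Suzuki coupling).** The biaryl is tri-ortho-substituted, the iodide sits next to a free chelated phenol, and the boronate can protodeboronate in the aqueous stage. The fallback sets out from 5 and 7 and comes back at 10. The 5-OH of 5 is benzylated (BnBr, K2CO3, NaI, DMF, 70 °C) to 5,7-bis(benzyloxy)-2-[3,4-bis(benzyloxy)phenyl]-6-iodo-4H-chromen-4-one F1. Boronate 9 is made from 7 in a separate flask and isolated. F1 and 9 are coupled (Pd(OAc)2, SPhos, K3PO4·H2O, toluene, 100 °C) to 3,4-bis(benzyloxy)-5-{5,7-bis(benzyloxy)-2-[3,4-bis(benzyloxy)phenyl]-4-oxo-4H-chromen-6-yl}benzaldehyde F2. MgBr2·OEt2 (toluene/Et2O, rt to 60 °C) then removes only the benzyl group peri to the flavone carbonyl by chelation-assisted cleavage and gives 10.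

**Step 6 (Claisen–Schmidt condensation).** Hydroxide can open the pyrone ring of the flavone, and the large aldehyde 10 is poorly soluble in alcoholic base. The fallback sets out from 7 and 12 and comes back at 13, with the order of events changed so that the flavone never meets hydroxide. Aldehyde 7 is condensed with 12 (KOH, EtOH, rt) to (E)-1-[2,4-bis(benzyloxy)-6-hydroxyphenyl]-3-[3,4-bis(benzyloxy)-5-bromophenyl]prop-2-en-1-one F3. Miyaura borylation (B2pin2, PdCl2(dppf), KOAc, dioxane, 80 °C) gives (E)-1-[2,4-bis(benzyloxy)-6-hydroxyphenyl]-3-[3,4-bis(benzyloxy)-5-(4,4,5,5-tetramethyl-1,3,2-dioxaborolan-2-yl)phenyl]prop-2-en-1-one F4. Suzuki coupling of F4 with 5 (Pd(OAc)2, SPhos, K3PO4, toluene/H2O, 80 °C) gives 13.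

**Step 7 (proposed new enantioselective cyclisation).** The basic flavone carbonyl may hold back the acid catalyst. The closure is reversible, so conversion may stop at an equilibrium and the ee may erode. The sense and level of induction are untested. Unreacted 13 can be recovered and resubmitted. The fallback uses known chemistry, sets out from 13 and comes back at 14. NaOAc in EtOH/THF at reflux cyclises 13 to racemic 5,7-bis(benzyloxy)-2-(3,4-bis(benzyloxy)-5-{7-(benzyloxy)-2-[3,4-bis(benzyloxy)phenyl]-5-hydroxy-4-oxo-4H-chromen-6-yl}phenyl)-2,3-dihydro-4H-chromen-4-one F5. Preparative chiral SFC (amylose tris(3,5-dimethylphenylcarbamate) phase, CO2/MeOH) separates 14 from its (2R)-enantiomer F6. F6 is put back under the NaOAc conditions, where ring opening to 13 and reclosure return it to F5 for another pass.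

## Further compounds

F1 | step 4 | 5,7-bis(benzyloxy)-2-[3,4-bis(benzyloxy)phenyl]-6-iodo-4H-chromen-4-one | O=c1cc(-c2ccc(OCc3ccccc3)c(OCc3ccccc3)c2)oc2cc(OCc3ccccc3)c(I)c(OCc3ccccc3)c12
F2 | step 4 | 3,4-bis(benzyloxy)-5-{5,7-bis(benzyloxy)-2-[3,4-bis(benzyloxy)phenyl]-4-oxo-4H-chromen-6-yl}benzaldehyde | O=Cc1cc(OCc2ccccc2)c(OCc2ccccc2)c(-c2c(OCc3ccccc3)cc3oc(-c4ccc(OCc5ccccc5)c(OCc5ccccc5)c4)cc(=O)c3c2OCc6ccccc6)c1
F3 | step 6 | (E)-1-[2,4-bis(benzyloxy)-6-hydroxyphenyl]-3-[3,4-bis(benzyloxy)-5-bromophenyl]prop-2-en-1-one | O=C(/C=C/c1cc(Br)c(OCc2ccccc2)c(OCc2ccccc2)c1)c1c(O)cc(OCc2ccccc2)cc1OCc1ccccc1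
F4 | step 6 | (E)-1-[2,4-bis(benzyloxy)-6-hydroxyphenyl]-3-[3,4-bis(benzyloxy)-5-(4,4,5,5-tetramethyl-1,3,2-dioxaborolan-2-yl)phenyl]prop-2-en-1-one | O=C(/C=C/c1cc(B2OC(C)(C)C(C)(C)O2)c(OCc2ccccc2)c(OCc2ccccc2)c1)c1c(O)cc(OCc2ccccc2)cc1OCc1ccccc1
F5 | step 7 | racemic 5,7-bis(benzyloxy)-2-(3,4-bis(benzyloxy)-5-{7-(benzyloxy)-2-[3,4-bis(benzyloxy)phenyl]-5-hydroxy-4-oxo-4H-chromen-6-yl}phenyl)-2,3-dihydro-4H-chromen-4-one | O=C1CC(c2cc(OCc3ccccc3)c(OCc3ccccc3)c(-c3c(OCc4ccccc4)cc4oc(-c5ccc(OCc6ccccc6)c(OCc6ccccc6)c5)cc(=O)c4c3O)c2)Oc2cc(OCc3ccccc3)cc(OCc3ccccc3)c21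
F6 | step 7 | (2R)-5,7-bis(benzyloxy)-2-(3,4-bis(benzyloxy)-5-{7-(benzyloxy)-2-[3,4-bis(benzyloxy)phenyl]-5-hydroxy-4-oxo-4H-chromen-6-yl}phenyl)-2,3-dihydro-4H-chromen-4-one | O=C1C[C@H](c2cc(OCc3ccccc3)c(OCc3ccccc3)c(-c3c(OCc4ccccc4)cc4oc(-c5ccc(OCc6ccccc6)c(OCc6ccccc6)c5)cc(=O)c4c3O)c2)Oc2cc(OCc3ccccc3)cc(OCc3ccccc3)c21
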